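**Plan**

- Retrosynthesis: the three phenols are unmasked last; the C8–CH2 bond to the lavandulyl chain is cut (sp2–sp3 Negishi coupling); ring C is then cut twice, at O1–C8a and at C4–C4a, which separates a ring A aryne from a ring B 3-hydroxy amide.
- Enabling feature: ring C is fused to ring A through the neighbouring carbons C8a (bearing O1) and C4a (bearing the C4 carbonyl), an ortho oxygen/acyl pair that an aryne can take up in one operation; the oxygen on C5, next to C4a, polarises that aryne so that the incoming oxygen bonds to C8a.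
- Forward: ring A (aryne precursor, from 5-methoxyresorcinol) and ring B with C2–C4 (hydroxy Weinreb amide, from 2',6'-dihydroxyacetophenone) are made separately and ring C is closed between them in one step; the ring B benzyl ethers are then exchanged for acetates so that only ring A is iodinated (C8), the chain is joined, and one acid step frees the phenols.
- Stereochemistry: C2 comes from a Noyori hydrogenation with (R)-BINAP and survives the annulation because the C2–O bond is never broken; the side-chain center comes from lipase resolution of racemic lavandulol. (S)-Lavandulol gives the chain named (R) in the target only because CH2–aryl ranks below isopropenyl where CH2–OH ranked above it.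

Key step: step 9

Assumption: Candida antarctica lipase B is taken to acetylate (R)-lavandulol faster, leaving the (S)-alcohol; were the preference the reverse, the (S)-acetate would be methanolysed (K2CO3, MeOH) to the same alcohol.

**Route**

Step 1
Reactants: 1 5-methoxyresorcinol
Product: 2 3-methoxy-5-(methoxymethoxy)phenol
Conditions: MOMCl (1.0 equiv), iPr2NEt (1.2 equiv), THF, 0 → 23 °C; chromatography, recovered 1 recycled
Reagents that add atoms: chloromethyl methyl ether, COCCl
Why: Williamson-type O-alkylation of one of two equivalent phenols with a single equivalent of the chloromethyl ether should give the mono-MOM ether as the main product of a statistical desymmetrisation, the bis-ether and unreacted diol being easily separated.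

Step 2
Reactants: 2 3-methoxy-5-(methoxymethoxy)phenol
Product: 3 3-methoxy-5-(methoxymethoxy)phenyl N-(propan-2-yl)carbamate
Conditions: iPrNCO (1.3 equiv), Et3N (0.2 equiv), CH2Cl2, 23 °C
Reagents that add atoms: isopropyl isocyanate, CC(C)N=C=O
Why: Amine-catalysed addition of the phenol to the isocyanate (carbamoylation) installs a secondary carbamate that directs metalation strongly and can later be removed under mild amine conditions.

Step 3
Reactants: 3 3-methoxy-5-(methoxymethoxy)phenyl N-(propan-2-yl)carbamate
Product: 7 5-methoxy-3-(methoxymethoxy)-2-(trimethylsilyl)phenyl N-(propan-2-yl)carbamate, via N-silyl carbamate 4 (not isolated), via aryllithium 5 (not isolated), via N-silyl C-silyl carbamate 6 (not isolated)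
Conditions: TBSOTf (1.1 equiv), TMEDA (1.1 equiv), Et2O, 0 → 23 °C; then TMEDA (2 equiv), n-BuLi (1.8 equiv), −78 °C; Me3SiCl (3 equiv), −78 → 23 °C; cold aq NaHSO4 work-up
Reagents that add atoms: chlorotrimethylsilane, C[Si](C)(C)Cl
Why: Directed ortho-metalation of the carbamate (N–H masked in the flask as its silyl derivative) should remove the proton between the carbamate and the MOM ether, the two strongest directing groups on the ring (the other carbamate-flanked site has only the weaker methoxy neighbour), and the aryllithium is silylated on carbon, the N-silyl group being lost on work-up.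

Step 4
Reactants: 7 5-methoxy-3-(methoxymethoxy)-2-(trimethylsilyl)phenyl N-(propan-2-yl)carbamate
Product: 9 5-methoxy-3-(methoxymethoxy)-2-(trimethylsilyl)phenyl trifluoromethanesulfonate, via silyl phenoxide 8 (not isolated)
Conditions: Et2NH (1.5 equiv), DBU (1.5 equiv), MeCN, 40 °C; then PhNTf2 (1.5 equiv), 23 °C
Reagents that add atoms: N-phenylbis(trifluoromethanesulfonimide), O=S(=O)(N(c1ccccc1)S(=O)(=O)C(F)(F)F)C(F)(F)F
Why: E1cB cleavage of the secondary carbamate (the isocyanate released is scavenged by diethylamine) frees the hindered ortho-silyl phenoxide, which is sulfonylated in the same flask by the mild triflyl donor without touching the aryl–silicon bond or the MOM ether.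

Step 5
Reactants: 10 2',6'-dihydroxyacetophenone
Product: 11 1-[2,6-bis(benzyloxy)phenyl]ethan-1-one
Conditions: BnBr (2.4 equiv), K2CO3 (3 equiv), DMF, 70 °C
Reagents that add atoms: benzyl bromide, BrCc1ccccc1
Why: Williamson ether synthesis in warm DMF benzylates both phenols, including the one hydrogen-bonded to the ketone, and benzyl is chosen because it withstands steps 6 to 9 and can later be removed without acid or base.

Step 6
Reactants: 11 1-[2,6-bis(benzyloxy)phenyl]ethan-1-one
Product: 13 methyl 3-[2,6-bis(benzyloxy)phenyl]-3-oxopropanoate, via sodium enolate 12 (not isolated)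
Conditions: NaH (3 equiv), (MeO)2CO (6 equiv), THF, reflux; AcOH quench at 0 °C
Reagents that add atoms: dimethyl carbonate, COC(=O)OC
Why: Crossed Claisen condensation (C-methoxycarbonylation of the methyl ketone enolate) is driven to completion by deprotonation of the beta-keto ester formed, and the ortho-disubstituted aryl group does not hinder the unsubstituted methyl terminus.

Step 7
Reactants: 13 methyl 3-[2,6-bis(benzyloxy)phenyl]-3-oxopropanoate
Product: 14 methyl (3S)-3-[2,6-bis(benzyloxy)phenyl]-3-hydroxypropanoate
Conditions: RuCl2[(R)-BINAP] (1 mol %), H2 (50 atm), MeOH, 50 °C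
Reagents that add atoms: none
Why: Noyori asymmetric hydrogenation of a beta-keto ester, in which the substrate chelates ruthenium through ketone and ester oxygens and the (R)-BINAP ligand fixes the carbonyl face that receives hydride, should give the (S)-alcohol in the sense established for aroylacetates (the descriptor is S because aryl outranks CH2CO2Me), with the benzyl ethers inert to this catalyst.

Step 8
Reactants: 14 methyl (3S)-3-[2,6-bis(benzyloxy)phenyl]-3-hydroxypropanoate
Product: 15 (3S)-3-[2,6-bis(benzyloxy)phenyl]-3-hydroxy-N-methoxy-N-methylpropanamide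
Conditions: MeNH(OMe)·HCl (3 equiv), iPrMgCl (6 equiv), THF, −20 → 0 °C
Reagents that add atoms: N,O-dimethylhydroxylamine hydrochloride, CNOC.Cl
Why: Aminolysis of the ester by the chloromagnesium amide of N,O-dimethylhydroxylamine (Weinreb amide formation) tolerates the free hydroxyl as its magnesium alkoxide at low temperature and does not touch the stereocenter.

Step 9
Reactants: 15 (3S)-3-[2,6-bis(benzyloxy)phenyl]-3-hydroxy-N-methoxy-N-methylpropanamide; 9 5-methoxy-3-(methoxymethoxy)-2-(trimethylsilyl)phenyl trifluoromethanesulfonate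
Product: 20 (2S)-2-[2,6-bis(benzyloxy)phenyl]-7-methoxy-5-(methoxymethoxy)chroman-4-one, via potassium alkoxide 16 (not isolated), via aryne 17 (not isolated), via aryl anion 18 (not isolated), via hemiaminal alkoxide 19 (not isolated)
Conditions: KH (1.05 equiv), THF, 0 °C; then 9 (1.4 equiv), Bu4N[Ph3SiF2] (1.6 equiv), THF (0.05 M), 0 → 23 °C; AcOH, then aq NH4Cl
Reagents that add atoms: none
Why: Proposed new method: fluoride removes the silyl group of 9 and triflate leaves to give aryne 17, whose triple bond is distorted by the inductively withdrawing MOM-oxygen on the future C5 so that alkoxide 16 bonds through oxygen to the remote aryne carbon (future C8a) and the negative charge appears at C4a; aryl anion 18 then adds to the Weinreb carbonyl in a 6-exo-trig closure of ring C, and hemiaminal alkoxide 19 should persist until the acidic quench releases ketone 20. The closest known reactions are the fluoride-triggered annulation of arynes with salicylate esters to xanthones (oxygen arylation, then acyl substitution by the aryl anion) and the Parham cyclisation of aryllithiums onto pendant Weinreb amides; a stereodefined aliphatic beta-hydroxy acid derivative has not been used as the partner. No stereocenter is formed: the C2–O bond is never broken and no chalcone-type intermediate is passed, so the configuration set in step 7 is carried into the flavanone. The step needs oxygen to attack C8a and not C4a, which the alkoxy group flanking the aryne secures, and it needs ring closure to outrun protonation of the aryl anion, which is why the alkoxide is made with KH (hydrogen as the only by-product) and an anhydrous fluoride source is used. The Weinreb amide is preferred to an ester because its alkoxide is far less prone to retro-aldol cleavage and cannot transesterify itself, its alpha-hydrogens are less readily taken by the aryl anion, and no alkoxide base is released beside a ketone that could open ring C by beta-elimination.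

Step 10
Reactants: 20 (2S)-2-[2,6-bis(benzyloxy)phenyl]-7-methoxy-5-(methoxymethoxy)chroman-4-one
Product: 21 (2S)-2-(2,6-dihydroxyphenyl)-7-methoxy-5-(methoxymethoxy)chroman-4-one
Conditions: H2 (1 atm), Pd/C (10 wt %), EtOAc, 23 °C
Reagents that add atoms: none
Why: Catalytic hydrogenolysis cleaves the two benzyl aryl ethers under neutral conditions, while the MOM ether, the ketone and the ring C benzylic C2–O bond (cleaved much more slowly than O-benzyl groups) should survive a short reaction at one atmosphere.

Step 11
Reactants: 21 (2S)-2-(2,6-dihydroxyphenyl)-7-methoxy-5-(methoxymethoxy)chroman-4-one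
Product: 22 (2S)-2-(2,6-diacetoxyphenyl)-7-methoxy-5-(methoxymethoxy)chroman-4-one
Conditions: Ac2O (3 equiv), pyridine (4 equiv), DMAP (5 mol %), CH2Cl2, 0 → 23 °C
Reagents that add atoms: acetic anhydride, CC(=O)OC(C)=O
Why: O-acylation of the two ring B phenols (nucleophilic catalysis by DMAP) turns the resorcinol-type ring B from the most electron-rich arene of the molecule into a deactivated one, so that the iodination that follows is confined to ring A.

Step 12
Reactants: 22 (2S)-2-(2,6-diacetoxyphenyl)-7-methoxy-5-(methoxymethoxy)chroman-4-one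
Product: 23 (2S)-2-(2,6-diacetoxyphenyl)-8-iodo-7-methoxy-5-(methoxymethoxy)chroman-4-one
Conditions: NIS (1.1 equiv), CF3CO2H (5 mol %), MeCN, 0 → 23 °C, dark
Reagents that add atoms: N-iodosuccinimide, O=C1CCC(=O)N1I
Why: Electrophilic aromatic iodination of ring A should occur at C8, between O1 and the 7-methoxy group, and not at C6, which is shielded by the 5-O-alkyl group that the peri carbonyl forces to point towards it (the regiochemistry known for 5,7-di-O-alkyl flavonoids), while the anhydrous, catalytic acid leaves the MOM ether intact.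

Step 13
Reactants: 24 racemic lavandulol
Product: 25 (S)-lavandulol, (2S)-5-methyl-2-(prop-1-en-2-yl)hex-4-en-1-ol
Conditions: Novozym 435 (immobilised Candida antarctica lipase B), vinyl acetate (0.7 equiv), hexane, 30 °C, run beyond half conversion; chromatography
Reagents that add atoms: none
Why: Lipase-catalysed kinetic resolution by enantioselective transesterification acetylates the faster-reacting (R)-alcohol, so that with conversion taken beyond one half the unreacted (S)-alcohol should remain in high enantiomeric purity and is separated from the acetate.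

Step 14
Reactants: 25 (S)-lavandulol
Product: 26 (2S)-5-methyl-2-(prop-1-en-2-yl)hex-4-en-1-yl iodide
Conditions: I2 (1.2 equiv), PPh3 (1.2 equiv), imidazole (1.5 equiv), CH2Cl2, 0 → 23 °C, dark
Reagents that add atoms: iodine, II
Why: Appel-type iodination converts the primary alcohol into the iodide by SN2 displacement at CH2, one carbon away from the stereocenter, which is therefore untouched.

Step 15
Reactants: 26 (2S)-5-methyl-2-(prop-1-en-2-yl)hex-4-en-1-yl iodide; 23 (2S)-2-(2,6-diacetoxyphenyl)-8-iodo-7-methoxy-5-(methoxymethoxy)chroman-4-one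
Product: 28 (2S)-2-(2,6-diacetoxyphenyl)-7-methoxy-5-(methoxymethoxy)-8-[(2R)-5-methyl-2-(prop-1-en-2-yl)hex-4-en-1-yl]chroman-4-one, via lavandulylzinc iodide 27 (not isolated)
Conditions: Zn dust (2 equiv, activated with BrCH2CH2Br and Me3SiCl), LiCl (1.5 equiv), THF, 30 °C; then 23 (0.7 equiv), Pd(OAc)2 (3 mol %), CPhos (6 mol %), THF, 23 → 40 °C
Reagents that add atoms: none
Why: Negishi sp3–sp2 cross-coupling, in which LiCl-assisted zinc insertion into the primary C–I bond leaves the beta stereocenter untouched and the bulky biarylphosphine favours reductive elimination over beta-hydride elimination at the hindered, electron-rich aryl iodide, should join the chain while ketone, acetates and MOM ether stay inert to the alkylzinc halide.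

Step 16
Reactants: 28 (2S)-2-(2,6-diacetoxyphenyl)-7-methoxy-5-(methoxymethoxy)-8-[(2R)-5-methyl-2-(prop-1-en-2-yl)hex-4-en-1-yl]chroman-4-one
Product: 29 exiguaflavanone B, (2S)-2-(2,6-dihydroxyphenyl)-5-hydroxy-7-methoxy-8-[(2R)-5-methyl-2-(prop-1-en-2-yl)hex-4-en-1-yl]chroman-4-one
Conditions: HCl (0.3 M in MeOH), 23 °C
Reagents that add atoms: none
Why: Acid-catalysed acetal exchange of the MOM ether and acid-catalysed transesterification of the two aryl acetates by methanol should free all three phenols together under dilute anhydrous acid at room temperature, conditions mild enough to spare the trisubstituted and 1,1-disubstituted olefins and the C2 center.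

**Compound list**

1 | 5-methoxyresorcinol (5-methoxybenzene-1,3-diol) | COc1cc(O)cc(O)c1 | starting material
2 | 3-methoxy-5-(methoxymethoxy)phenol | COCOc1cc(O)cc(OC)c1 | intermediate
3 | 3-methoxy-5-(methoxymethoxy)phenyl N-(propan-2-yl)carbamate | COCOc1cc(OC)cc(OC(=O)NC(C)C)c1 | intermediate
4 | 3-methoxy-5-(methoxymethoxy)phenyl N-(tert-butyldimethylsilyl)-N-(propan-2-yl)carbamate | COCOc1cc(OC)cc(OC(=O)N(C(C)C)[Si](C)(C)C(C)(C)C)c1 | intermediate
5 | [6-{[(tert-butyldimethylsilyl)(propan-2-yl)carbamoyl]oxy}-4-methoxy-2-(methoxymethoxy)phenyl]lithium | COCOc1cc(OC)cc(OC(=O)N(C(C)C)[Si](C)(C)C(C)(C)C)c1[Li] | intermediate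
6 | 5-methoxy-3-(methoxymethoxy)-2-(trimethylsilyl)phenyl N-(tert-butyldimethylsilyl)-N-(propan-2-yl)carbamate | COCOc1cc(OC)cc(OC(=O)N(C(C)C)[Si](C)(C)C(C)(C)C)c1[Si](C)(C)C | intermediate
7 | 5-methoxy-3-(methoxymethoxy)-2-(trimethylsilyl)phenyl N-(propan-2-yl)carbamate | COCOc1cc(OC)cc(OC(=O)NC(C)C)c1[Si](C)(C)C | intermediate
8 | 5-methoxy-3-(methoxymethoxy)-2-(trimethylsilyl)phenol (present as its DBU salt) | COCOc1cc(OC)cc(O)c1[Si](C)(C)C | intermediate
9 | 5-methoxy-3-(methoxymethoxy)-2-(trimethylsilyl)phenyl trifluoromethanesulfonate | COCOc1cc(OC)cc(OS(=O)(=O)C(F)(F)F)c1[Si](C)(C)C | intermediate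
10 | 2',6'-dihydroxyacetophenone, 1-(2,6-dihydroxyphenyl)ethan-1-one | CC(=O)c1c(O)cccc1O | starting material
11 | 1-[2,6-bis(benzyloxy)phenyl]ethan-1-one | CC(=O)c1c(OCc2ccccc2)cccc1OCc1ccccc1 | intermediate
12 | sodium 1-[2,6-bis(benzyloxy)phenyl]-3-methoxy-3-oxoprop-1-en-1-olate | COC(=O)C=C([O-])c1c(OCc2ccccc2)cccc1OCc1ccccc1.[Na+] | intermediate
13 | methyl 3-[2,6-bis(benzyloxy)phenyl]-3-oxopropanoate | COC(=O)CC(=O)c1c(OCc2ccccc2)cccc1OCc1ccccc1 | intermediate
14 | methyl (3S)-3-[2,6-bis(benzyloxy)phenyl]-3-hydroxypropanoate | COC(=O)C[C@H](O)c1c(OCc2ccccc2)cccc1OCc1ccccc1 | intermediate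
15 | (3S)-3-[2,6-bis(benzyloxy)phenyl]-3-hydroxy-N-methoxy-N-methylpropanamide | CON(C)C(=O)C[C@H](O)c1c(OCc2ccccc2)cccc1OCc1ccccc1 | intermediate
16 | potassium (1S)-1-[2,6-bis(benzyloxy)phenyl]-3-[methoxy(methyl)amino]-3-oxopropan-1-olate | CON(C)C(=O)C[C@H]([O-])c1c(OCc2ccccc2)cccc1OCc1ccccc1.[K+] | intermediate
17 | 5-methoxy-3-(methoxymethoxy)benzyne (triple bond between the former triflate and silyl carbons) | COCOC1=CC(OC)=CC#C1 | intermediate
18 | potassium 2-{(1S)-1-[2,6-bis(benzyloxy)phenyl]-3-[methoxy(methyl)amino]-3-oxopropoxy}-4-methoxy-6-(methoxymethoxy)benzen-1-ide | CON(C)C(=O)C[C@H](Oc1cc(OC)cc(OCOC)[c-]1)c1c(OCc2ccccc2)cccc1OCc1ccccc1.[K+] | intermediate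
19 | potassium (2S)-2-[2,6-bis(benzyloxy)phenyl]-7-methoxy-4-[methoxy(methyl)amino]-5-(methoxymethoxy)chroman-4-olate (both C4 epimers) | COc1cc(OCOC)c2c(c1)O[C@H](c1c(OCc3ccccc3)cccc1OCc1ccccc1)CC2([O-])N(C)OC.[K+] | intermediate
20 | (2S)-2-[2,6-bis(benzyloxy)phenyl]-7-methoxy-5-(methoxymethoxy)chroman-4-one | COc1cc(OCOC)c2c(c1)O[C@H](c1c(OCc3ccccc3)cccc1OCc1ccccc1)CC2=O | intermediate
21 | (2S)-2-(2,6-dihydroxyphenyl)-7-methoxy-5-(methoxymethoxy)chroman-4-one | COc1cc(OCOC)c2c(c1)O[C@H](c1c(O)cccc1O)CC2=O | intermediate
22 | (2S)-2-(2,6-diacetoxyphenyl)-7-methoxy-5-(methoxymethoxy)chroman-4-one | COc1cc(OCOC)c2c(c1)O[C@H](c1c(OC(C)=O)cccc1OC(C)=O)CC2=O | intermediate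
23 | (2S)-2-(2,6-diacetoxyphenyl)-8-iodo-7-methoxy-5-(methoxymethoxy)chroman-4-one | COc1cc(OCOC)c2c(c1I)O[C@H](c1c(OC(C)=O)cccc1OC(C)=O)CC2=O | intermediate
24 | racemic lavandulol, 5-methyl-2-(prop-1-en-2-yl)hex-4-en-1-ol | C=C(C)C(CC=C(C)C)CO | starting material
25 | (S)-lavandulol, (2S)-5-methyl-2-(prop-1-en-2-yl)hex-4-en-1-ol | C=C(C)[C@H](CC=C(C)C)CO | intermediate
26 | (2S)-5-methyl-2-(prop-1-en-2-yl)hex-4-en-1-yl iodide | C=C(C)[C@H](CC=C(C)C)CI | intermediate
27 | iodo[(2S)-5-methyl-2-(prop-1-en-2-yl)hex-4-en-1-yl]zinc | C=C(C)[C@H](CC=C(C)C)C[Zn]I | intermediate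
28 | (2S)-2-(2,6-diacetoxyphenyl)-7-methoxy-5-(methoxymethoxy)-8-[(2R)-5-methyl-2-(prop-1-en-2-yl)hex-4-en-1-yl]chroman-4-one | C=C(C)[C@H](CC=C(C)C)Cc1c(OC)cc(OCOC)c2c1O[C@H](c1c(OC(C)=O)cccc1OC(C)=O)CC2=O | intermediate
29 | exiguaflavanone B, (2S)-2-(2,6-dihydroxyphenyl)-5-hydroxy-7-methoxy-8-[(2R)-5-methyl-2-(prop-1-en-2-yl)hex-4-en-1-yl]chroman-4-one | C=C(C)[C@H](CC=C(C)C)Cc1c(OC)cc(O)c2c1O[C@H](c1c(O)cccc1O)CC2=O | target

**Step count and risks**

Total step count: 16. Longest linear sequence: 10 steps (from 10 through steps 5–12, 15 and 16; the line from 1 through steps 1–4, 9–12, 15 and 16 is equally long).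

Steps most likely to fail:

1. Step 9 (proposed new method). The aryl anion may take a proton before it closes ring C, most plausibly from the alpha-CH2 through a six-membered transition state, which would trigger beta-elimination of the aryloxide. The alkoxide may also be silylated or add at the wrong aryne carbon, or the hemiaminal may collapse early and expose the ketone to base. The fallback uses known reactions only, sets out from keto ester 13 and from 5-methoxyresorcinol 1, and returns at flavanone 20. Hydrogenation of 13 with RuCl2[(S)-BINAP] would give methyl (3R)-3-[2,6-bis(benzyloxy)phenyl]-3-hydroxypropanoate F1, which is converted as in step 8 into (3R)-3-[2,6-bis(benzyloxy)phenyl]-3-hydroxy-N-methoxy-N-methylpropanamide F2. Exhaustive MOM protection of 1 would give 1-methoxy-3,5-bis(methoxymethoxy)benzene F3, which n-BuLi (THF, 0 °C) metalates between the two MOM ethers to [4-methoxy-2,6-bis(methoxymethoxy)phenyl]lithium F4. Addition of excess F4 to F2 should give (3R)-3-[2,6-bis(benzyloxy)phenyl]-3-hydroxy-1-[4-methoxy-2,6-bis(methoxymethoxy)phenyl]propan-1-one F5. Chelation-assisted cleavage of one of its two equivalent MOM ethers (MgBr2·OEt2) would give (3R)-3-[2,6-bis(benzyloxy)phenyl]-3-hydroxy-1-[2-hydroxy-4-methoxy-6-(methoxymethoxy)phenyl]propan-1-one F6. A Mitsunobu etherification (PPh3, DIAD, THF) then closes ring C with inversion at the carbinol carbon, so the (3R)-alcohol delivers the (2S)-flavanone 20.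

2. Step 15. Zinc insertion may stall, transmetalation to a palladium center flanked by two ortho oxygen substituents may be slow, and beta-hydride elimination from the alkylpalladium intermediate would reduce the aryl iodide instead of alkylating it. The fallback sets out from iodide 26 (with aryl iodide 23) and returns at 28. Iodine–lithium exchange on 26 (t-BuLi, Et2O, −78 °C) would give [(2S)-5-methyl-2-(prop-1-en-2-yl)hex-4-en-1-yl]lithium F7, which is trapped by B-methoxy-9-BBN as lithium [(2S)-5-methyl-2-(prop-1-en-2-yl)hex-4-en-1-yl](methoxy)-9-borabicyclo[3.3.1]nonan-9-uide F8. This borinate transfers its primary alkyl group to palladium without added base (PdCl2(dppf), DMF/THF, 23 → 50 °C), a B-alkyl Suzuki–Miyaura coupling with 23 that avoids both the zinc insertion and any basic activator.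

3. Step 3. Lithiation may occur in part at the other carbamate-flanked position (between carbamate and methoxy), and the silyl triflate may attack the MOM acetal before it silylates nitrogen. The fallback fixes the regiochemistry by symmetry, sets out from 1 and returns at 9. The bis-MOM ether F3 is lithiated between its two MOM groups to F4 (both as in the first fallback) and quenched with BrCCl2CCl2Br to give 2-bromo-5-methoxy-1,3-bis(methoxymethoxy)benzene F9. Methanolic HCl would then give 2-bromo-5-methoxybenzene-1,3-diol F10, and (Me3Si)2NH its bis(trimethylsilyl) ether, [(2-bromo-5-methoxy-1,3-phenylene)bis(oxy)]bis(trimethylsilane) F11. Bromine–lithium exchange with n-BuLi at −78 °C is followed by a retro-Brook shift of one silyl group from oxygen to carbon, giving lithium 5-methoxy-2-(trimethylsilyl)-3-[(trimethylsilyl)oxy]phenolate F12. Tf2O converts this into 5-methoxy-2-(trimethylsilyl)-3-[(trimethylsilyl)oxy]phenyl trifluoromethanesulfonate F13, and methanol in the work-up removes the remaining O-silyl group to give 3-hydroxy-5-methoxy-2-(trimethylsilyl)phenyl trifluoromethanesulfonate F14. MOMCl and iPr2NEt then give 9.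

**Further compounds**

F1 | step 9 | methyl (3R)-3-[2,6-bis(benzyloxy)phenyl]-3-hydroxypropanoate | COC(=O)C[C@@H](O)c1c(OCc2ccccc2)cccc1OCc1ccccc1
F2 | step 9 | (3R)-3-[2,6-bis(benzyloxy)phenyl]-3-hydroxy-N-methoxy-N-methylpropanamide | CON(C)C(=O)C[C@@H](O)c1c(OCc2ccccc2)cccc1OCc1ccccc1
F3 | step 9 | 1-methoxy-3,5-bis(methoxymethoxy)benzene | COCOc1cc(OC)cc(OCOC)c1
F4 | step 9 | [4-methoxy-2,6-bis(methoxymethoxy)phenyl]lithium | COCOc1cc(OC)cc(OCOC)c1[Li]
F5 | step 9 | (3R)-3-[2,6-bis(benzyloxy)phenyl]-3-hydroxy-1-[4-methoxy-2,6-bis(methoxymethoxy)phenyl]propan-1-one | COCOc1cc(OC)cc(OCOC)c1C(=O)C[C@@H](O)c1c(OCc2ccccc2)cccc1OCc1ccccc1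
F6 | step 9 | (3R)-3-[2,6-bis(benzyloxy)phenyl]-3-hydroxy-1-[2-hydroxy-4-methoxy-6-(methoxymethoxy)phenyl]propan-1-one | COCOc1cc(OC)cc(O)c1C(=O)C[C@@H](O)c1c(OCc2ccccc2)cccc1OCc1ccccc1
F7 | step 15 | [(2S)-5-methyl-2-(prop-1-en-2-yl)hex-4-en-1-yl]lithium | C=C(C)[C@H](CC=C(C)C)C[Li]
F8 | step 15 | lithium [(2S)-5-methyl-2-(prop-1-en-2-yl)hex-4-en-1-yl](methoxy)-9-borabicyclo[3.3.1]nonan-9-uide | C=C(C)[C@H](CC=C(C)C)C[B-]1(OC)C2CCCC1CCC2.[Li+]
F9 | step 3 | 2-bromo-5-methoxy-1,3-bis(methoxymethoxy)benzene | COCOc1cc(OC)cc(OCOC)c1Br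
F10 | step 3 | 2-bromo-5-methoxybenzene-1,3-diol | COc1cc(O)c(Br)c(O)c1
F11 | step 3 | [(2-bromo-5-methoxy-1,3-phenylene)bis(oxy)]bis(trimethylsilane) | COc1cc(O[Si](C)(C)C)c(Br)c(O[Si](C)(C)C)c1
F12 | step 3 | lithium 5-methoxy-2-(trimethylsilyl)-3-[(trimethylsilyl)oxy]phenolate | COc1cc([O-])c([Si](C)(C)C)c(O[Si](C)(C)C)c1.[Li+]
F13 | step 3 | 5-methoxy-2-(trimethylsilyl)-3-[(trimethylsilyl)oxy]phenyl trifluoromethanesulfonate | COc1cc(OS(=O)(=O)C(F)(F)F)c([Si](C)(C)C)c(O[Si](C)(C)C)c1
F14 | step 3 | 3-hydroxy-5-methoxy-2-(trimethylsilyl)phenyl trifluoromethanesulfonate | COc1cc(O)c([Si](C)(C)C)c(OS(=O)(=O)C(F)(F)F)c1
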